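**Retrosynthetic overview**

- The target is disconnected last at the side-chain ester: the primary hydroxyl of hydroxytyrosol opens a trans-fused bicyclic δ-lactone in which the C3 hydroxymethyl group and the C4 acetic acid arm are tied together.
- That lactone comes from a malonate-type δ-lactone by two oxidation-level changes: the C6 carbonyl is taken to C6–H (enol triflate, Pd/formate) and a cyclic acetal across the C3 and C4 substituents is oxidised to the lactone.
- Key disconnection: C4–C5 and C2–C3 are formed together in an amine-catalysed Michael/α-alkylation between an enal and a 1-chloroethyl malonate, giving the O1–C6 ring as a δ-lactone with all three stereocentres.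
- Enabling feature: at the lactone oxidation level C5 is a malonate carbon (nucleophile) whose ester oxygen O1 already carries C2 as an acetaldehyde-level electrophile (CH(Cl)CH3), while C3–C4 is the α,β-bond of an enal whose CHO is the later CH2OH.
- Ring order: ring A (O1–C6 ring, step 3), then temporary ring B (acetal, later lactone, across C3/C4; step 4), which is opened in step 8.

Key step: step 3

Assumption: the SMILES is read as the (2R,3R,4S) isomer (ring substituents all-trans); the target locants O1, C2 (CH3), C3 (CH2OH), C4 (CH2CO2R), C5 (CO2Me), C6 are used for the corresponding atoms of every intermediate.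

**Step 1**
Reactants: 1 methyl 3-chloro-3-oxopropanoate (methyl malonyl chloride); 2 acetaldehyde
Product: 3 1-chloroethyl methyl propanedioate (racemic)
Conditions: ZnCl2 (2 mol%), CH2Cl2, −10 °C to rt
Reagents that add atoms: none
Why: Lewis acid-catalysed addition of an acyl chloride across an aldehyde C=O (the standard 1-chloroalkyl ester synthesis) joins the two pieces; the new centre is racemic, which is acceptable because it is labile and is reset in step 3.

**Step 2**
Reactants: 4 4,4-diethoxybut-1-ene; 5 (E)-but-2-enal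
Product: 6 (E)-5,5-diethoxypent-2-enal
Conditions: second-generation Hoveyda–Grubbs catalyst (2 mol%), CH2Cl2, 40 °C
Reagents that add atoms: none
Why: Olefin cross-metathesis of a terminal alkene with crotonaldehyde should give the E-enal with loss of propene, and the diethyl acetal carries the future acetic ester arm at an oxidation level that does not acidify the γ-position of the enal.

**Step 3**
Reactants: 3 1-chloroethyl methyl propanedioate; 6 (E)-5,5-diethoxypent-2-enal
Product: 8 methyl (4S,5S,6R)-4-(2,2-diethoxyethyl)-5-formyl-6-methyl-2-oxooxane-3-carboxylate, via Michael adduct 7 (not isolated)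
Conditions: (R)-2-[diphenyl(trimethylsilyloxy)methyl]pyrrolidine (20 mol%), 2,6-lutidine (1.2 equiv), CHCl3, 0 °C to rt
Reagents that add atoms: none
Why: Proposed new method: the amine condenses with enal 6 to an iminium ion, the malonate C–H of 3 adds to its β-carbon on the face left open by the diphenyl(silyloxy)methyl group (forming C4–C5 and fixing C4 as S), and the resulting enamine displaces chloride from the tethered 1-chloroethyl ester carbon in a 6-exo-tet C-alkylation (forming C2–C3) before hydrolysis returns the catalyst. The closest known reaction type is the prolinol silyl ether-catalysed domino Michael/α-alkylation of enals with bromomalonates and 4-bromoacetoacetates, which gives cyclopropanes and cyclopentanones; here an oxygen is built into the tether so that the same cascade closes a δ-lactone. C3 should be set trans to the C4 substituent because the enamine is attacked anti to it and the α-formyl centre can equilibrate; C2 should be set by a chair-like transition state with the methyl group equatorial, the racemic C–Cl centre of 3 being funnelled into it by chloride exchange with the lutidinium chloride formed. The step needs C-alkylation of the enamine to win over N-alkylation of the catalyst and over alkylation of the malonate; the hindered pyrrolidine nitrogen, the intramolecular six-membered closure and the impossibility of a four-membered malonate self-alkylation should secure this. The all-equatorial lactone is also the thermodynamic isomer, so any β-elimination and re-addition of the carboxylate should converge on 8.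

**Step 4**
Reactants: 8 methyl (4S,5S,6R)-4-(2,2-diethoxyethyl)-5-formyl-6-methyl-2-oxooxane-3-carboxylate
Product: 10 methyl (1R,4aS,8aR)-6-ethoxy-1-methyl-3-oxooctahydropyrano[3,4-c]pyran-4-carboxylate (trans-fused lactone acetal, epimers at C4 and C6 of this name), via hydroxy lactone 9 (not isolated)
Conditions: NaBH4, MeOH, −40 °C; then camphorsulfonic acid (cat.), CH2Cl2, rt
Reagents that add atoms: none
Why: Chemoselective borohydride reduction of the aldehyde (the malonate-type lactone is shielded as its enolate) followed at once by acid-catalysed intramolecular transacetalisation locks the new alcohol and the side-chain acetal in a six-membered cyclic acetal before the alcohol can translactonise; the acetal carbon forms as an inconsequential anomeric mixture.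

**Step 5**
Reactants: 10 methyl (1R,4aS,8aR)-6-ethoxy-1-methyl-3-oxooctahydropyrano[3,4-c]pyran-4-carboxylate
Product: 11 methyl (1R,4aS,8aR)-6-ethoxy-1-methyl-3-{[(trifluoromethyl)sulfonyl]oxy}-1,4a,5,6,8,8a-hexahydropyrano[3,4-c]pyran-4-carboxylate
Conditions: NaN(SiMe3)2, PhNTf2, THF, −78 °C
Reagents that add atoms: N-phenylbis(trifluoromethanesulfonimide), O=S(=O)(N(c1ccccc1)S(=O)(=O)C(F)(F)F)C(F)(F)F
Why: Enol triflate formation from a 1,3-dicarbonyl: the only acidic C–H lies between the lactone and ester carbonyls, and sulfonylation of the ring-carbonyl oxygen gives the endocyclic, ester-conjugated ketene acetal triflate (as for α-alkoxycarbonyl lactams) without involving a stereocentre.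

**Step 6**
Reactants: 11 methyl (1R,4aS,8aR)-6-ethoxy-1-methyl-3-{[(trifluoromethyl)sulfonyl]oxy}-1,4a,5,6,8,8a-hexahydropyrano[3,4-c]pyran-4-carboxylate
Product: 12 methyl (1R,4aS,8aR)-6-ethoxy-1-methyl-1,4a,5,6,8,8a-hexahydropyrano[3,4-c]pyran-4-carboxylate
Conditions: Pd(OAc)2 (5 mol%), PPh3, HCO2H, Et3N, DMF, 60 °C
Reagents that add atoms: none
Why: Palladium-catalysed formate reduction of a vinyl triflate (oxidative addition of zerovalent palladium, hydride from formate, reductive elimination) replaces OTf by H and so delivers the β-alkoxyacrylate of the target ring without touching the acetal or any stereocentre.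

**Step 7**
Reactants: 12 methyl (1R,4aS,8aR)-6-ethoxy-1-methyl-1,4a,5,6,8,8a-hexahydropyrano[3,4-c]pyran-4-carboxylate
Product: 14 methyl (1R,4aS,8aR)-1-methyl-6-oxo-1,4a,5,6,8,8a-hexahydropyrano[3,4-c]pyran-4-carboxylate, via lactol 13 (not isolated)
Conditions: pyridinium p-toluenesulfonate, acetone–H2O, 50 °C; then TEMPO (10 mol%), PhI(OAc)2, CH2Cl2, rt
Reagents that add atoms: water, O
Why: Acetal hydrolysis to the lactol followed by oxoammonium (TEMPO/PhI(OAc)2) lactol-to-lactone oxidation brings the masked arm to the carboxyl level, while the electron-poor enol ether and all stereocentres stay untouched.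

**Step 8**
Reactants: 14 methyl (1R,4aS,8aR)-1-methyl-6-oxo-1,4a,5,6,8,8a-hexahydropyrano[3,4-c]pyran-4-carboxylate; 15 2-(3,4-dihydroxyphenyl)ethanol (hydroxytyrosol)
Product: 16 2-(3,4-dihydroxyphenyl)ethyl 2-[(2R,3R,4S)-3-(hydroxymethyl)-5-(methoxycarbonyl)-2-methyl-3,4-dihydro-2H-pyran-4-yl]acetate
Conditions: immobilised Candida antarctica lipase B (Novozym 435), 15 (5 equiv), 2-methylbutan-2-ol, 4 Å molecular sieves, 45 °C
Reagents that add atoms: none
Why: Lipase-catalysed transesterification (alcoholysis of a δ-lactone through the acyl-enzyme) should acylate only the primary aliphatic hydroxyl of hydroxytyrosol, opening the lactone to the side-chain ester and freeing the C3 hydroxymethyl group under neutral conditions in which no stereocentre can epimerise.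

**Compound list**

1 | methyl 3-chloro-3-oxopropanoate | COC(=O)CC(Cl)=O | starting material
2 | acetaldehyde | CC=O | starting material
3 | 1-chloroethyl methyl propanedioate (racemic) | COC(=O)CC(=O)OC(C)Cl | intermediate
4 | 4,4-diethoxybut-1-ene | C=CCC(OCC)OCC | starting material
5 | (E)-but-2-enal | C/C=C/C=O | starting material
6 | (E)-5,5-diethoxypent-2-enal | O=C/C=C/CC(OCC)OCC | intermediate
7 | 1-chloroethyl methyl 2-[(3R)-1,1-diethoxy-5-oxopentan-3-yl]propanedioate (Michael adduct, mixture at the malonate and C–Cl centres) | O=CC[C@@H](C(C(=O)OC)C(=O)OC(C)Cl)CC(OCC)OCC | intermediate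
8 | methyl (4S,5S,6R)-4-(2,2-diethoxyethyl)-5-formyl-6-methyl-2-oxooxane-3-carboxylate | COC(=O)C1C(=O)O[C@H](C)[C@@H](C=O)[C@@H]1CC(OCC)OCC | intermediate
9 | methyl (4S,5R,6R)-4-(2,2-diethoxyethyl)-5-(hydroxymethyl)-6-methyl-2-oxooxane-3-carboxylate | COC(=O)C1C(=O)O[C@H](C)[C@@H](CO)[C@@H]1CC(OCC)OCC | intermediate
10 | methyl (1R,4aS,8aR)-6-ethoxy-1-methyl-3-oxooctahydropyrano[3,4-c]pyran-4-carboxylate | COC(=O)C1C(=O)O[C@H](C)[C@H]2COC(OCC)C[C@H]12 | intermediate
11 | methyl (1R,4aS,8aR)-6-ethoxy-1-methyl-3-{[(trifluoromethyl)sulfonyl]oxy}-1,4a,5,6,8,8a-hexahydropyrano[3,4-c]pyran-4-carboxylate | COC(=O)C1=C(OS(=O)(=O)C(F)(F)F)O[C@H](C)[C@H]2COC(OCC)C[C@H]12 | intermediate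
12 | methyl (1R,4aS,8aR)-6-ethoxy-1-methyl-1,4a,5,6,8,8a-hexahydropyrano[3,4-c]pyran-4-carboxylate | COC(=O)C1=CO[C@H](C)[C@H]2COC(OCC)C[C@H]12 | intermediate
13 | methyl (1R,4aS,8aR)-6-hydroxy-1-methyl-1,4a,5,6,8,8a-hexahydropyrano[3,4-c]pyran-4-carboxylate (lactol) | COC(=O)C1=CO[C@H](C)[C@H]2COC(O)C[C@H]12 | intermediate
14 | methyl (1R,4aS,8aR)-1-methyl-6-oxo-1,4a,5,6,8,8a-hexahydropyrano[3,4-c]pyran-4-carboxylate | COC(=O)C1=CO[C@H](C)[C@H]2COC(=O)C[C@H]12 | intermediate
15 | 2-(3,4-dihydroxyphenyl)ethanol (hydroxytyrosol) | OCCc1ccc(O)c(O)c1 | starting material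
16 | 2-(3,4-dihydroxyphenyl)ethyl 2-[(2R,3R,4S)-3-(hydroxymethyl)-5-(methoxycarbonyl)-2-methyl-3,4-dihydro-2H-pyran-4-yl]acetate | COC(=O)C1=CO[C@H](C)[C@@H](CO)[C@@H]1CC(=O)OCCc1ccc(O)c(O)c1 | target

**Step count**

Total steps: 8. Longest linear sequence: 7 (steps 2 to 8, or step 1 and steps 3 to 8).

**Steps most likely to fail**

Step 3 (proposed method). N-alkylation of the amine catalyst by the 1-chloroethyl ester, or β-elimination of the carboxylate from the β-acyloxy aldehyde, may outrun or undo the 6-exo-tet closure. The fallback uses known chemistry, sets out from acetaldehyde 2 and comes back at lactone 14. Boron aldol reaction (Bu2BOTf, Et3N, soft enolisation to the dienol borinate, α-attack) of commercial (4S)-4-benzyl-3-[(E)-but-2-enoyl]-1,3-oxazolidin-2-one with 2 should give the syn aldol (4S)-4-benzyl-3-[(2S,3R)-2-ethenyl-3-hydroxybutanoyl]-1,3-oxazolidin-2-one F1, which fixes C2 and C3. LiBH4 removes the auxiliary to give (2R,3R)-2-ethenylbutane-1,3-diol F2. Silylation of the primary hydroxyl (TBSCl, imidazole) gives (2R,3R)-3-({[tert-butyl(dimethyl)silyl]oxy}methyl)pent-4-en-2-ol F3. Cross-metathesis with methyl acrylate (second-generation Hoveyda–Grubbs catalyst) gives methyl (2E,4R,5R)-4-({[tert-butyl(dimethyl)silyl]oxy}methyl)-5-hydroxyhex-2-enoate F4. Its sodium alkoxide (NaH, THF) adds to methyl propiolate and the vinyl anion closes onto the enoate (oxa-Michael/Michael, C4 substituent trans) to give methyl (2R,3R,4S)-3-({[tert-butyl(dimethyl)silyl]oxy}methyl)-4-(2-methoxy-2-oxoethyl)-2-methyl-3,4-dihydro-2H-pyran-5-carboxylate F5. Bu4NF then frees the hydroxymethyl group, which lactonises onto the CH2CO2Me arm to give 14.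

Step 8. The lipase-mediated lactone opening is reversible and may stall at partial conversion or re-close on work-up. The fallback sets out from 14 and comes back at 16. LiOH (1 equiv, THF–H2O, 0 °C) opens the lactone to lithium 2-[(2R,3R,4S)-3-(hydroxymethyl)-5-(methoxycarbonyl)-2-methyl-3,4-dihydro-2H-pyran-4-yl]acetate F6. TBSCl/imidazole followed by K2CO3/MeOH work-up gives 2-[(2R,3R,4S)-3-({[tert-butyl(dimethyl)silyl]oxy}methyl)-5-(methoxycarbonyl)-2-methyl-3,4-dihydro-2H-pyran-4-yl]acetic acid F7. Mitsunobu esterification (PPh3, diisopropyl azodicarboxylate) with 15, which activates only its aliphatic hydroxyl, gives methyl (2R,3R,4S)-3-({[tert-butyl(dimethyl)silyl]oxy}methyl)-4-{2-[2-(3,4-dihydroxyphenyl)ethoxy]-2-oxoethyl}-2-methyl-3,4-dihydro-2H-pyran-5-carboxylate F8. HF·pyridine then gives 16.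

Step 5. Sulfonylation on the exocyclic ester oxygen, or fragmentation of the malonate-type enolate with loss of the ring alkoxide, may compete with formation of the ring enol triflate. The fallback sets out from 10 and comes back at 12. i-Bu2AlH (CH2Cl2, −78 °C) reduces the more electrophilic lactone carbonyl to the lactol methyl (1R,4aS,8aR)-6-ethoxy-3-hydroxy-1-methyloctahydropyrano[3,4-c]pyran-4-carboxylate F9. MsCl/Et3N then dehydrates it through the ester enolate (E1cB) to 12.

**Further compounds**

F1 | step 3 | (4S)-4-benzyl-3-[(2S,3R)-2-ethenyl-3-hydroxybutanoyl]-1,3-oxazolidin-2-one | C[C@@H](O)[C@H](C=C)C(=O)N1[C@@H](Cc2ccccc2)COC1=O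
F2 | step 3 | (2R,3R)-2-ethenylbutane-1,3-diol | C[C@@H](O)[C@H](C=C)CO
F3 | step 3 | (2R,3R)-3-({[tert-butyl(dimethyl)silyl]oxy}methyl)pent-4-en-2-ol | C[C@@H](O)[C@H](C=C)CO[Si](C)(C)C(C)(C)C
F4 | step 3 | methyl (2E,4R,5R)-4-({[tert-butyl(dimethyl)silyl]oxy}methyl)-5-hydroxyhex-2-enoate | C[C@@H](O)[C@H](/C=C/C(=O)OC)CO[Si](C)(C)C(C)(C)C
F5 | step 3 | methyl (2R,3R,4S)-3-({[tert-butyl(dimethyl)silyl]oxy}methyl)-4-(2-methoxy-2-oxoethyl)-2-methyl-3,4-dihydro-2H-pyran-5-carboxylate | COC(=O)C1=CO[C@H](C)[C@@H](CO[Si](C)(C)C(C)(C)C)[C@@H]1CC(=O)OC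
F6 | step 8 | lithium 2-[(2R,3R,4S)-3-(hydroxymethyl)-5-(methoxycarbonyl)-2-methyl-3,4-dihydro-2H-pyran-4-yl]acetate | COC(=O)C1=CO[C@H](C)[C@@H](CO)[C@@H]1CC(=O)[O-].[Li+]
F7 | step 8 | 2-[(2R,3R,4S)-3-({[tert-butyl(dimethyl)silyl]oxy}methyl)-5-(methoxycarbonyl)-2-methyl-3,4-dihydro-2H-pyran-4-yl]acetic acid | COC(=O)C1=CO[C@H](C)[C@@H](CO[Si](C)(C)C(C)(C)C)[C@@H]1CC(=O)O
F8 | step 8 | methyl (2R,3R,4S)-3-({[tert-butyl(dimethyl)silyl]oxy}methyl)-4-{2-[2-(3,4-dihydroxyphenyl)ethoxy]-2-oxoethyl}-2-methyl-3,4-dihydro-2H-pyran-5-carboxylate | COC(=O)C1=CO[C@H](C)[C@@H](CO[Si](C)(C)C(C)(C)C)[C@@H]1CC(=O)OCCc1ccc(O)c(O)c1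
F9 | step 5 | methyl (1R,4aS,8aR)-6-ethoxy-3-hydroxy-1-methyloctahydropyrano[3,4-c]pyran-4-carboxylate | COC(=O)C1C(O)O[C@H](C)[C@H]2COC(OCC)C[C@H]12
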